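**Plan**

1. The target is read as the (2R,5R), 2,5-cis-disubstituted oxane (ring O1, C2–C6; side chain C1'–C13' counted from C5). Cis means one axial substituent, so no thermodynamically controlled ring closure is used.
2. Retrosynthetic cuts: the CO2H of the acrylic acid (back to C2–C≡CH, CO and H2O); C6'–C7', then C2'–C3' (two decarboxylative alkenylations); the C2–alkynyl bond (addition to the ring oxocarbenium ion); the C5–C1' bond (Michael addition to tert-butyl acrylate).
3. Forward: the oxane ring arises first, as a δ-lactone from an auxiliary-bound 4-substituted heptanedioate. C2 is then alkynylated, the C5 propanoic acid arm is extended by two alkenyl iodide modules (C3'–C6', then C7'–C13'), and the silylalkyne is finally turned into the acrylic acid.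
4. Stereochemistry: C5 from an oxazolidinone-controlled titanium-enolate Michael addition. C2 from axial attack on the 5-substituted oxocarbenium ion (gives 2,5-cis). Both (E)-olefins from syn-carboalumination of terminal alkynes, carried through the couplings with retention.
5. Enabling feature: C6' is a primary carbon two atoms from the methyl-bearing olefinic carbon C4', so a carboxyl on C6' makes the precursor a plain 4-methylalk-4-enoic acid whose CO2 is lost in the event. C7' is the hydrogen-bearing end of the trisubstituted C7'=C8' olefin, so its partner is an (E)-1-iodo-2-methylalk-1-ene. The oxane ring stays a spectator because the radical-accepting acrylic acid at C2 is held as a silylalkyne.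

Key step: step 14

**Route**

Step 1
Reactants: 1 (4R)-4-benzyl-1,3-oxazolidin-2-one; 2 methyl 5-chloro-5-oxopentanoate
Product: 3 methyl 5-[(4R)-4-benzyl-2-oxo-1,3-oxazolidin-3-yl]-5-oxopentanoate
Conditions: Et3N, DMAP (cat.), CH2Cl2, 0 °C → rt
Reagents that add atoms: none
Why: N-acylation of the oxazolidinone by an acid chloride under Et3N/DMAP catalysis is a standard auxiliary loading and leaves the methyl ester untouched.

Step 2
Reactants: 3; 4 tert-butyl prop-2-enoate
Product: 6 7-tert-butyl 1-methyl (4S)-4-{[(4R)-4-benzyl-2-oxo-1,3-oxazolidin-3-yl]carbonyl}heptanedioate, via chlorotitanium enolate 5 (not isolated)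
Conditions: TiCl4/Ti(OiPr)4 (3:1, gives TiCl3(OiPr)), iPr2NEt, CH2Cl2, 0 °C; then 4, 0 °C → rt
Reagents that add atoms: none
Why: Auxiliary-controlled titanium-enolate Michael addition: the chelated (Z)-enolate 5 should add to the acrylate on the face opposite the benzyl group, which sets the stereocentre that becomes ring C5 (the methyl ester arm becomes ring atoms C2–C4, the tert-butyl ester arm the side chain).

Step 3
Reactants: 6
Product: 8 tert-butyl 3-[(3S)-6-oxooxan-3-yl]propanoate, via hydroxy diester 7 (not isolated)
Conditions: NaBH4, THF/H2O (4:1), 0 °C → rt; then PPTS (cat.), PhMe, 60 °C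
Reagents that add atoms: none
Why: Reductive cleavage of the N-acyl oxazolidinone by NaBH4 in wet THF should give the primary alcohol without reducing the esters, and acid-catalysed lactonisation then occurs only at the methyl ester (six-membered δ-lactone) because the tert-butyl ester resists transesterification, so the two arms are told apart with the stereocentre untouched.

Step 4
Reactants: 8
Product: 10 tert-butyl 3-[(3S)-6-(acetyloxy)oxan-3-yl]propanoate (both C6 epimers), via aluminium lactolate 9 (not isolated)
Conditions: iBu2AlH (1.1 equiv), CH2Cl2, −78 °C; then pyridine, DMAP, Ac2O, −78 → −20 °C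
Reagents that add atoms: acetic anhydride, CC(=O)OC(C)=O
Why: Reductive acetylation of a lactone: the tetrahedral aluminium lactolate 9 is stable at −78 °C and is acetylated in situ to the α-acetoxy ether, the tert-butyl ester being far less reactive towards iBu2AlH at this temperature.

Step 5
Reactants: 10; 11 ethynyltri(propan-2-yl)silane
Product: 14 tert-butyl 3-[(3S,6R)-6-{[tri(propan-2-yl)silyl]ethynyl}oxan-3-yl]propanoate, via lithium acetylide 12 (not isolated), via alkynylalane 13 (not isolated)
Conditions: 11, n-BuLi, PhMe, −78 → 0 °C; Me2AlCl, 0 °C → rt; then 10, CH2Cl2, 0 °C → rt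
Reagents that add atoms: none
Why: The Lewis-acidic alkynylalane ionises the anomeric acetate to the 5-substituted oxocarbenium ion (half-chair with the C5 chain pseudo-equatorial) and delivers the alkynyl group along the axial trajectory that leads directly to a chair (C-glycosylation-type addition to an oxocarbenium ion), which should place the alkyne axial and cis to the C5 substituent and so set C2 as R.

Step 6
Reactants: 14
Product: 15 3-[(3S,6R)-6-{[tri(propan-2-yl)silyl]ethynyl}oxan-3-yl]propanoic acid
Conditions: CF3CO2H/CH2Cl2 (1:4), 0 °C → rt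
Reagents that add atoms: none
Why: Acidolysis of the tert-butyl ester (loss of 2-methylpropene) frees the carboxyl handle at a stage where no acid-sensitive trisubstituted olefin is yet present; the silylalkyne and the ring ether are stable to CF3CO2H.

Step 7
Reactants: 16 pent-4-yn-1-ol
Product: 18 (4E)-5-iodo-4-methylpent-4-en-1-ol, via alkenylalane 17 (not isolated)
Conditions: Me3Al (3 equiv), Cp2ZrCl2 (0.25 equiv), CH2Cl2, 0 °C → rt; then I2, THF, −30 → 0 °C
Reagents that add atoms: trimethylaluminium, C[Al](C)C; iodine, II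
Why: Zirconium-catalysed Negishi carboalumination adds methyl and aluminium syn across the terminal alkyne with the metal at the terminus, and iodinolysis of the C–Al bond with retention should give the (E)-alkenyl iodide (the hydroxyl is carried as its aluminium alkoxide).

Step 8
Reactants: 18
Product: 19 (4E)-5-iodo-4-methylpent-4-enoic acid
Conditions: TEMPO (cat.), PhI(OAc)2 (2.2 equiv), MeCN/H2O (1:1), rt
Reagents that add atoms: water, O
Why: Oxoammonium (TEMPO/PhI(OAc)2) oxidation of a primary alcohol to the carboxylic acid via the aldehyde hydrate; the alkenyl iodide is inert to this oxidant.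

Step 9
Reactants: 19
Product: 20 methyl (4E)-5-iodo-4-methylpent-4-enoate
Conditions: MeI, K2CO3, DMF, rt
Reagents that add atoms: iodomethane, CI
Why: SN2 O-methylation of the carboxylate protects the acid of this module, so that only one carboxyl is activated in step 10.

Step 10
Reactants: 15; 20
Product: 22 methyl (4E)-4-methyl-7-[(3R,6R)-6-{[tri(propan-2-yl)silyl]ethynyl}oxan-3-yl]hept-4-enoate, via phthalimide ester 21 (not isolated)
Conditions: 15, N-hydroxyphthalimide, N,N'-diisopropylcarbodiimide, DMAP (cat.), CH2Cl2, rt; evaporate; then 20 (1.5 equiv), NiCl2·6H2O (10 mol %), 2,2'-bipyridine (10 mol %), AgNO3 (0.3 equiv), LiCl, DMF, Mg anode/reticulated vitreous carbon cathode, undivided cell, constant current, rt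
Reagents that add atoms: none
Why: Nickel-electrocatalytic decarboxylative alkenylation (the reaction type of the key step): the primary radical released from redox-active ester 21 is captured by the alkenylnickel species formed from 20, so the C2'–C3' bond should form with retention of the (E)-geometry while the ester, silylalkyne and ring ether stay inert.

Step 11
Reactants: 22
Product: 23 (4E)-4-methyl-7-[(3R,6R)-6-{[tri(propan-2-yl)silyl]ethynyl}oxan-3-yl]hept-4-enoic acid
Conditions: LiOH·H2O, THF/MeOH/H2O (3:1:1), rt; then 1 M HCl to pH 3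
Reagents that add atoms: lithium hydroxide, [Li+].[OH-]
Why: Saponification of the methyl ester; the tri(propan-2-yl)silyl alkyne withstands LiOH (the reason this silyl group was chosen), and base is used instead of acid because a 4-methylalk-4-enoic acid would lactonise under strong acid.

Step 12
Reactants: 24 5-bromo-2-methylpent-2-ene
Product: 25 6-methylhept-5-en-1-yne
Conditions: LiC≡CH·H2NCH2CH2NH2 (1.5 equiv), DMSO, 10 °C → rt
Reagents that add atoms: lithium acetylide–ethylenediamine complex, [Li]C#C.NCCN
Why: SN2 alkylation of lithium acetylide by a primary homoallylic bromide in DMSO.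

Step 13
Reactants: 25
Product: 27 (1E)-1-iodo-2,6-dimethylhepta-1,5-diene, via alkenylalane 26 (not isolated)
Conditions: Me3Al (2 equiv), Cp2ZrCl2 (0.25 equiv), CH2Cl2, 0 °C → rt; then I2, THF, −30 → 0 °C
Reagents that add atoms: trimethylaluminium, C[Al](C)C; iodine, II
Why: Negishi carboalumination–iodination as in step 7: syn addition of CH3–Al and iodinolysis with retention should fix the (E)-geometry of what becomes C7'=C8'.

Step 14
Reactants: 23; 27
Product: 29 tri(propan-2-yl){[(2R,5R)-5-[(3E,7E)-4,8,12-trimethyltrideca-3,7,11-trien-1-yl]oxan-2-yl]ethynyl}silane, via phthalimide ester 28 (not isolated)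
Conditions: 23, N-hydroxyphthalimide, N,N'-diisopropylcarbodiimide, DMAP (cat.), CH2Cl2, rt; evaporate; then 27 (1.5–2 equiv), NiCl2·6H2O (10 mol %), 2,2'-bipyridine (10 mol %), AgNO3 (0.3 equiv), LiCl, DMF, Mg anode/reticulated vitreous carbon cathode, undivided cell, constant current, rt
Reagents that add atoms: none
Why: The cathode, coated in situ with silver nanoparticles from AgNO3, reduces the bipyridine–nickel catalyst to low-valent nickel, which adds oxidatively to the C–I bond of 27 with retention of olefin geometry and transfers one electron to the N-(acyloxy)phthalimide 28, which loses phthalimide anion and CO2 to give the primary C6' radical; capture of this radical by the alkenylnickel species gives a trivalent nickel intermediate that reductively eliminates the C6'–C7' bond, the Mg anode supplying the electrons. The closest known reaction type is the nickel-catalysed electrochemical coupling of redox-active esters of 4-methylalk-4-enoic acids with (E)-2-methylalk-1-enyl iodides used to assemble 1,5-polyene terpenoids, of which this is a direct application joining two electrophilic carbons. No ring is closed and no stereocentre is formed; the C7'=C8' geometry is fixed in 27 by the syn-carboalumination of step 13 and should pass through oxidative addition and reductive elimination unchanged. The step needs cross-coupling to win over homodimerisation of either partner and over hydrodecarboxylation, which excess 27, constant-current generation of the reduced catalyst and the silver-coated cathode (which keeps nickel from plating out) are meant to secure. It also needs the homoallylic radical to be trapped faster than its reversible 3-exo closure onto C4', which could erode the C3'=C4' geometry. The hindered silylalkyne, the ring ether and the remote trisubstituted olefins are inert to the radical and to low-valent nickel, and the acrylic acid, which would be a radical acceptor, is absent because it is still masked as the silylalkyne.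

Step 15
Reactants: 29
Product: 30 (2R,5R)-2-ethynyl-5-[(3E,7E)-4,8,12-trimethyltrideca-3,7,11-trien-1-yl]oxane
Conditions: Bu4NF, THF, 0 °C → rt
Reagents that add atoms: none
Why: Fluoride-induced protodesilylation of the alkynylsilane unmasks the terminal alkyne; nothing else in 29 reacts with Bu4NF.

Step 16
Reactants: 30
Product: 31 rhopaloic acid B, 2-[(2R,5R)-5-[(3E,7E)-4,8,12-trimethyltrideca-3,7,11-trien-1-yl]oxan-2-yl]prop-2-enoic acid
Conditions: Pd(OAc)2 (5 mol %), 2-(diphenylphosphino)pyridine (40 mol %), CH3SO3H (20 mol %), CO (10 bar), H2O (10 equiv), THF, 50 °C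
Reagents that add atoms: carbon monoxide, [C-]#[O+]; water, O
Why: Palladium-catalysed Markovnikov hydroxycarbonylation of a terminal alkyne: a cationic palladium hydride carrying the pyridylphosphine adds across C≡C with palladium at the internal carbon, and CO insertion followed by hydrolysis of the acylpalladium should give the 2-substituted acrylic acid without base (no risk of C2 epimerisation by ring opening and reclosure), the unactivated trisubstituted olefins not inserting under these buffered conditions.

**Compound list**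

1 | (4R)-4-benzyl-1,3-oxazolidin-2-one | O=C1N[C@H](Cc2ccccc2)CO1 | starting material
2 | methyl 5-chloro-5-oxopentanoate | COC(=O)CCCC(=O)Cl | starting material
3 | methyl 5-[(4R)-4-benzyl-2-oxo-1,3-oxazolidin-3-yl]-5-oxopentanoate | COC(=O)CCCC(=O)N1[C@H](Cc2ccccc2)COC1=O | intermediate
4 | tert-butyl prop-2-enoate | C=CC(=O)OC(C)(C)C | starting material
5 | (Z)-dichloro(propan-2-olato)titanium enolate of 3 | COC(=O)CC/C=C(\O[Ti](Cl)(Cl)OC(C)C)N1[C@H](Cc2ccccc2)COC1=O | intermediate
6 | 7-tert-butyl 1-methyl (4S)-4-{[(4R)-4-benzyl-2-oxo-1,3-oxazolidin-3-yl]carbonyl}heptanedioate | COC(=O)CC[C@@H](CCC(=O)OC(C)(C)C)C(=O)N1[C@H](Cc2ccccc2)COC1=O | intermediate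
7 | 7-tert-butyl 1-methyl (4S)-4-(hydroxymethyl)heptanedioate | COC(=O)CC[C@@H](CCC(=O)OC(C)(C)C)CO | intermediate
8 | tert-butyl 3-[(3S)-6-oxooxan-3-yl]propanoate | O=C1CC[C@@H](CCC(=O)OC(C)(C)C)CO1 | intermediate
9 | bis(2-methylpropyl)aluminium lactolate of 8 | CC(C)C[Al](CC(C)C)OC1CC[C@@H](CCC(=O)OC(C)(C)C)CO1 | intermediate
10 | tert-butyl 3-[(3S)-6-(acetyloxy)oxan-3-yl]propanoate (both C6 epimers) | CC(=O)OC1CC[C@@H](CCC(=O)OC(C)(C)C)CO1 | intermediate
11 | ethynyltri(propan-2-yl)silane | C#C[Si](C(C)C)(C(C)C)C(C)C | starting material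
12 | lithium [tri(propan-2-yl)silyl]acetylide | [Li]C#C[Si](C(C)C)(C(C)C)C(C)C | intermediate
13 | dimethyl{[tri(propan-2-yl)silyl]ethynyl}alane | C[Al](C)C#C[Si](C(C)C)(C(C)C)C(C)C | intermediate
14 | tert-butyl 3-[(3S,6R)-6-{[tri(propan-2-yl)silyl]ethynyl}oxan-3-yl]propanoate | CC(C)[Si](C(C)C)(C(C)C)C#C[C@H]1CC[C@@H](CCC(=O)OC(C)(C)C)CO1 | intermediate
15 | 3-[(3S,6R)-6-{[tri(propan-2-yl)silyl]ethynyl}oxan-3-yl]propanoic acid | CC(C)[Si](C(C)C)(C(C)C)C#C[C@H]1CC[C@@H](CCC(=O)O)CO1 | intermediate
16 | pent-4-yn-1-ol | C#CCCCO | starting material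
17 | dimethylaluminium alkoxide of [(1E)-5-hydroxy-2-methylpent-1-en-1-yl]dimethylalane | C[Al](C)OCCC/C(C)=C/[Al](C)C | intermediate
18 | (4E)-5-iodo-4-methylpent-4-en-1-ol | OCCC/C(C)=C/I | intermediate
19 | (4E)-5-iodo-4-methylpent-4-enoic acid | OC(=O)CC/C(C)=C/I | intermediate
20 | methyl (4E)-5-iodo-4-methylpent-4-enoate | COC(=O)CC/C(C)=C/I | intermediate
21 | 1,3-dioxoisoindol-2-yl 3-[(3S,6R)-6-{[tri(propan-2-yl)silyl]ethynyl}oxan-3-yl]propanoate | CC(C)[Si](C(C)C)(C(C)C)C#C[C@H]1CC[C@@H](CCC(=O)ON2C(=O)c3ccccc3C2=O)CO1 | intermediate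
22 | methyl (4E)-4-methyl-7-[(3R,6R)-6-{[tri(propan-2-yl)silyl]ethynyl}oxan-3-yl]hept-4-enoate | CC(C)[Si](C(C)C)(C(C)C)C#C[C@H]1CC[C@@H](CC/C=C(\C)CCC(=O)OC)CO1 | intermediate
23 | (4E)-4-methyl-7-[(3R,6R)-6-{[tri(propan-2-yl)silyl]ethynyl}oxan-3-yl]hept-4-enoic acid | CC(C)[Si](C(C)C)(C(C)C)C#C[C@H]1CC[C@@H](CC/C=C(\C)CCC(=O)O)CO1 | intermediate
24 | 5-bromo-2-methylpent-2-ene | CC(C)=CCCBr | starting material
25 | 6-methylhept-5-en-1-yne | C#CCCC=C(C)C | intermediate
26 | [(1E)-2,6-dimethylhepta-1,5-dien-1-yl]dimethylalane | C[Al](C)/C=C(\C)CCC=C(C)C | intermediate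
27 | (1E)-1-iodo-2,6-dimethylhepta-1,5-diene | I/C=C(\C)CCC=C(C)C | intermediate
28 | 1,3-dioxoisoindol-2-yl (4E)-4-methyl-7-[(3R,6R)-6-{[tri(propan-2-yl)silyl]ethynyl}oxan-3-yl]hept-4-enoate | CC(C)[Si](C(C)C)(C(C)C)C#C[C@H]1CC[C@@H](CC/C=C(\C)CCC(=O)ON2C(=O)c3ccccc3C2=O)CO1 | intermediate
29 | tri(propan-2-yl){[(2R,5R)-5-[(3E,7E)-4,8,12-trimethyltrideca-3,7,11-trien-1-yl]oxan-2-yl]ethynyl}silane | CC(C)[Si](C(C)C)(C(C)C)C#C[C@H]1CC[C@@H](CC/C=C(\C)CC/C=C(\C)CCC=C(C)C)CO1 | intermediate
30 | (2R,5R)-2-ethynyl-5-[(3E,7E)-4,8,12-trimethyltrideca-3,7,11-trien-1-yl]oxane | C#C[C@H]1CC[C@@H](CC/C=C(\C)CC/C=C(\C)CCC=C(C)C)CO1 | intermediate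
31 | rhopaloic acid B, 2-[(2R,5R)-5-[(3E,7E)-4,8,12-trimethyltrideca-3,7,11-trien-1-yl]oxan-2-yl]prop-2-enoic acid | C=C(C(=O)O)[C@H]1CC[C@@H](CC/C=C(\C)CC/C=C(\C)CCC=C(C)C)CO1 | target

**Step count and risks**

Total step count: 16. Longest linear sequence: 11 steps (steps 1–6, 10, 11, 14, 15, 16).

Most likely to fail:

Step 14. The primary radical may be lost to hydrogen abstraction or dimerisation before nickel captures it, the alkenyl iodide may homocouple, the electrodes may passivate, or reversible cyclopropylcarbinyl formation may erode the C3'=C4' geometry. The fallback is a two-electron sp3–sp2 cross-coupling that sets out from acid 23 and returns at 29. Acid 23 is esterified with N-hydroxypyridine-2-thione (dicyclohexylcarbodiimide, CH2Cl2, dark) to the thiohydroxamate (Barton) ester F1. Photolysis with CHI3 (Barton decarboxylative iodination, fast iodine-atom transfer) should give the homoallylic iodide F2. Zinc insertion (Zn dust, LiCl, THF) gives the alkylzinc iodide F3, which is coupled with 27 under Pd(PPh3)4 (zerovalent palladium, Negishi coupling of a homoallylzinc with an (E)-alkenyl iodide, retention of geometry) to give 29.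

Step 16. The palladium hydride may insert with the wrong regiochemistry (linear acid), may cause migration of the chain olefins, or the acid co-catalyst may open the ring at the activated C2–O bond. The fallback sets out from alkyne 30 and returns at 31 by stoichiometric regiocontrol. Molybdenum-catalysed α-selective hydrostannation (Mo(CO)3(CNtBu)3, Bu3SnH, THF, 55 °C; the propargylic oxygen directs tin to the internal carbon) gives the 1-stannylvinyl oxane F4. Iododestannylation (I2, CH2Cl2, 0 °C) gives the 1-iodovinyl oxane F5. Methoxycarbonylation (Pd(PPh3)4, CO 1 atm, MeOH, Et3N, DMF, 50 °C) gives the methyl acrylate F6, and near-neutral hydrolysis (Me3SnOH, 1,2-dichloroethane, 70 °C) gives 31.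

Step 5. Facial selectivity in the capture of the oxocarbenium ion may be poor (2,5-trans product), ionisation of the acetate may be incomplete, or the tert-butyl ester may be lost to the Lewis acid. The fallback sets C2 by reagent control and closes the ring by Williamson etherification; it sets out from lactone 8 and returns at 14. Addition of lithium acetylide 12 (THF, −78 °C) to 8 gives the hydroxy ynone F7. Noyori asymmetric transfer hydrogenation (RuCl[(R,R)-TsDPEN](p-cymene), iPrOH, rt) should give the (7R)-propargylic diol F8. Selective sulfonylation of the primary hydroxyl (TsCl, Et3N, Me3N·HCl cat., CH2Cl2, 0 °C) gives the monotosylate F9. NaH (THF, 0 °C → rt) then closes the oxane by 6-exo-tet displacement at the primary carbon, leaving both stereocentres untouched, to give 14.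

**Further compounds**

F1 | step 14 | 2-sulfanylidenepyridin-1(2H)-yl (4E)-4-methyl-7-[(3R,6R)-6-{[tri(propan-2-yl)silyl]ethynyl}oxan-3-yl]hept-4-enoate | CC(C)[Si](C(C)C)(C(C)C)C#C[C@H]1CC[C@@H](CC/C=C(\C)CCC(=O)ON2C=CC=CC2=S)CO1
F2 | step 14 | {[(2R,5R)-5-[(3E)-6-iodo-4-methylhex-3-en-1-yl]oxan-2-yl]ethynyl}tri(propan-2-yl)silane | CC(C)[Si](C(C)C)(C(C)C)C#C[C@H]1CC[C@@H](CC/C=C(\C)CCI)CO1
F3 | step 14 | iodo{(3E)-3-methyl-6-[(3R,6R)-6-{[tri(propan-2-yl)silyl]ethynyl}oxan-3-yl]hex-3-en-1-yl}zinc | CC(C)[Si](C(C)C)(C(C)C)C#C[C@H]1CC[C@@H](CC/C=C(\C)CC[Zn]I)CO1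
F4 | step 16 | tributyl{1-[(2R,5R)-5-[(3E,7E)-4,8,12-trimethyltrideca-3,7,11-trien-1-yl]oxan-2-yl]ethenyl}stannane | C=C([Sn](CCCC)(CCCC)CCCC)[C@H]1CC[C@@H](CC/C=C(\C)CC/C=C(\C)CCC=C(C)C)CO1
F5 | step 16 | (2R,5R)-2-(1-iodoethenyl)-5-[(3E,7E)-4,8,12-trimethyltrideca-3,7,11-trien-1-yl]oxane | C=C(I)[C@H]1CC[C@@H](CC/C=C(\C)CC/C=C(\C)CCC=C(C)C)CO1
F6 | step 16 | methyl 2-[(2R,5R)-5-[(3E,7E)-4,8,12-trimethyltrideca-3,7,11-trien-1-yl]oxan-2-yl]prop-2-enoate | C=C(C(=O)OC)[C@H]1CC[C@@H](CC/C=C(\C)CC/C=C(\C)CCC=C(C)C)CO1
F7 | step 5 | tert-butyl (4S)-4-(hydroxymethyl)-7-oxo-9-[tri(propan-2-yl)silyl]non-8-ynoate | CC(C)[Si](C(C)C)(C(C)C)C#CC(=O)CC[C@@H](CCC(=O)OC(C)(C)C)CO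
F8 | step 5 | tert-butyl (4S,7R)-7-hydroxy-4-(hydroxymethyl)-9-[tri(propan-2-yl)silyl]non-8-ynoate | CC(C)[Si](C(C)C)(C(C)C)C#C[C@H](O)CC[C@@H](CCC(=O)OC(C)(C)C)CO
F9 | step 5 | tert-butyl (4S,7R)-7-hydroxy-4-{[(4-methylbenzenesulfonyl)oxy]methyl}-9-[tri(propan-2-yl)silyl]non-8-ynoate | CC(C)[Si](C(C)C)(C(C)C)C#C[C@H](O)CC[C@@H](CCC(=O)OC(C)(C)C)COS(=O)(=O)c1ccc(C)cc1
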